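## The problem

Compound 12 is a spiro biflavonoid. C2 of a 4,6-dihydroxybenzofuran-3(2H)-one is at the same time C3 of a 2-(4-hydroxyphenyl)-2,3-dihydrofuran, and that dihydrofuran is fused through O7 and C8 to ring A of (2R,3S)-afzelechin.

A synthesis has to build a fully substituted carbon that carries an aryl ether oxygen (O1), a ketone carbon, a di-ortho-substituted aryl ring and a benzylic CH. Of the four stereocentres, the two of the pyran ring can be bought with afzelechin, but ring A lies between them and the spiro carbon, so they cannot be relied on to control it. The spiro carbon (S), once fixed, is directly bonded to the dihydrofuran CH (S) and can control that centre.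

Six free phenols on electron-rich rings, two of them of the phloroglucinol type, rule out strong oxidants and strong base late in the route. The flavan C2–O bond and the dihydrofuran CH–O7 bond are benzylic ethers para to a phenol and can reopen to quinone methides under acid or heat, which threatens both centres with epimerisation. The α-aryloxy ketone would be cleaved by dissolving metals.

The feature that opens the route is the dihydrofuran CH. It is the benzylic carbon of a 4-hydroxybenzyl group, it is attached to a carbon without hydrogen, and it lies five atoms from the ring A phenol oxygen O7. The CH–O7 bond is therefore the adduct of O7 to a para-quinone methide.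

## Retrosynthesis

**12 to 10 (through 11).** The CH–O7 bond is cut, which opens the dihydrofuran and leads through the para-quinone methide 11 to the 2-aryl-2-benzylbenzofuranone 10. The neighbouring cuts at the spiro carbon (C8–C or O1–C) would have to create the fully substituted carbon late, on a finished dihydrofuran. This cut instead asks only that a phenol add to an electrophile which the substrate produces from its own CH2 group. Compound 10 has one ring and one stereocentre fewer than 12. The forward reaction must dehydrogenate the 4-hydroxybenzyl CH2 of 10 and leave untouched the phloroglucinol rings and two other benzylic positions that also stand para to a phenol: flavan C2–H (ring B phenol) and flavan C4–H2 (O7–H). It must then close 5-exo with the aryl group on the side of O1. A flavoprotein oxidase of the vanillyl-alcohol oxidase family is chosen because it recognises a para-alkylphenol by shape, whereas a chemical oxidant would go for the most electron-rich ring.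

**10 to 9.** No skeletal bond is cut. The seven hydroxyl groups of 10 are traced back to benzyl ethers in 9, because the two C–C bond formations at the future spiro carbon use enolate and palladium chemistry that free phloroglucinol rings do not tolerate. Benzyl ethers are preferred to acetal or silyl groups since they all leave together under neutral conditions; acid could ionise the C2–O1 bond, which is benzylic to ring A.

**9 to 7 and 8.** The C2–CH2 bond is cut, giving the enolisable 2-arylbenzofuranone 7 and the benzylic bromide 8. The reverse order, with the benzyl group in place and ring A introduced last, was set aside. A cation at C2 of a benzofuran-3-one is an acyl-substituted oxocarbenium ion with cyclopentadienyl-cation character, and E1 loss of a benzylic proton would compete with substitution. Enolate arylation at a carbon that becomes fully substituted, with a di-ortho-substituted aryl halide, is sterically implausible. Compound 7 has no fully substituted carbon. The forward step must alkylate a hindered ambident enolate at carbon and on the correct face; as the flavan centres are remote, a chiral phase-transfer cation is asked to supply the bias, and the epimers, being diastereomers, can be separated.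

**7 to 4 and 6.** The C2–C8 bond is cut, giving the aryl bromide 4 and the ketone 6. A palladium-catalysed α-arylation is preferred to an electrophilic substitution on ring A, because the bromine fixes C8 against C6 beforehand and the secondary enolate carbon is still accessible. The product is more acidic than 6, which should stop the reaction after one arylation.

**4 to 3 to 1, and 6 to 5.** Bromide 4 comes from the tetrabenzyl ether 3 by bromination at C8, the known site for per-O-benzylated flavan-3-ols, and 3 from (+)-afzelechin 1, which supplies both pyran stereocentres. Ketone 6 is the dibenzyl ether of 4,6-dihydroxybenzofuran-3(2H)-one 5.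

## Roads not taken

**Alternative 1:** The cut is at the C(spiro)–O bond, which is made first by a titanium–tartrate-catalysed asymmetric epoxidation of the (E)-allylic alcohol A1 to the cis-2,3-diaryl epoxy alcohol A2.
- Merit: the tertiary ether carbon is set with absolute, reagent-based control, independent of the flavan. In this respect the road is better than the chosen plan, which relies on a catalyst-biased alkylation and a separation of diastereomers.
- Weak points: the oxirane carbon of A2 that carries ring A is tertiary and benzylic to a trioxygenated ring, so the Lewis-acidic titanium medium can ionise it and erase the centre just set. A2 also still lacks the whole benzofuranone ring: the primary alcohol must be oxidised, the epoxide oxygen arylated at a tertiary carbon, and the benzylic C–O bond exchanged for O7.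
- Comparison: the chosen plan accepts weaker control of the fully substituted centre, but ketone, ring oxygen and both aryl groups are already in place when that centre is formed, and the route is much shorter.

**Alternative 2:** The cut is at the pyran O1–C2 bond of the flavan, which is closed last. The 1,2-diol A3 is converted with an orthoformate and mild acid into a dioxolanylium ion, which the ring D phenol opens at the benzylic carbon with inversion to give the 2,3-trans flavan 3-formate A4.
- Merit: the key step is of a known type and stereospecific, and the epimerisable flavan C2 is not exposed to any earlier step. Here it is better than the chosen plan.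
- Weak points: A3 already contains the spiro ketone and the dihydrofuran, so the hardest part of the target has to be built on a ring D without any chiral information. The diol needs its own asymmetric step. A 4-alkoxybenzylic dioxolanylium ion can open by an SN1 path and lose the 2,3-trans relation.
- Comparison: the chosen plan takes both pyran centres from 1 at no cost in steps and spends its effort only on the spiro ring.

**Alternative 3:** The cut is at the O1–aryl and aryl–CO bonds of the benzofuranone. The tertiary alkoxide of hydroxy ester A5 adds to the aryne released by fluoride from silyl triflate A6, and the resulting aryl anion closes onto the ester to give the protected spiro ketone A7.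
- Merit: two bonds and a ring form in one convergent step at a preformed fully substituted carbon, using a known reaction type. In precedent it is at least equal to the chosen plan.
- Weak points: the alkoxide is tertiary and flanked by a di-ortho-substituted aryl ring, and protonation of the aryl anion can stop the sequence at the aryl ether. A7 is the CH epimer of the target (aryl trans to O1), so after desilylation a quinone methide equilibration is needed, followed by acidic removal of the acetal groups next to a benzylic ether that itself opens under acid.
- Comparison: the chosen plan uses the same quinone methide to form the bond rather than to correct it, and ends on the unprotected target.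

Key step: step 7

Remark: C2 of the benzofuranone in 7 is enolisable and is carried as an epimer mixture; the oxidase of step 7 is assumed to be an active-site-enlarged eugenol oxidase variant obtained by directed evolution.

## Route

**Step 1**
Reactants: 1 (+)-afzelechin
Product: 3 3,5,7,4'-tetra-O-benzylafzelechin, via 5,7,4'-tri-O-benzylafzelechin 2 (not isolated)
Conditions: BnBr, K2CO3, DMF, 0 °C→rt; then NaH, 0 °C→rt, same flask
Reagents that add atoms: benzyl bromide, BrCc1ccccc1
Why: Williamson etherification; the carbonate benzylates the three phenols and the alkoxide formed with NaH then benzylates the secondary 3-OH, while the C2 and C3 centres of 1 are carried through unchanged.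

**Step 2**
Reactants: 3 3,5,7,4'-tetra-O-benzylafzelechin
Product: 4 8-bromo-3,5,7,4'-tetra-O-benzylafzelechin
Conditions: NBS, CH2Cl2, −78 °C→0 °C
Reagents that add atoms: N-bromosuccinimide, O=C1CCC(=O)N1Br
Why: Electrophilic aromatic bromination; ring A is the only trioxygenated ring and C8 is the established site of monobromination in per-O-benzylated flavan-3-ols, C6 being shielded by two flanking benzyloxy groups.

**Step 3**
Reactants: 5 4,6-dihydroxybenzofuran-3(2H)-one
Product: 6 4,6-bis(benzyloxy)benzofuran-3(2H)-one
Conditions: BnBr, K2CO3, DMF, rt→60 °C
Reagents that add atoms: benzyl bromide, BrCc1ccccc1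
Why: Williamson etherification of the two acidic phenols (vinylogous acids) with a weak base, so that the phenoxides rather than the C2 enolate are alkylated; warming is needed for the 4-OH, which is hydrogen-bonded to the ketone.

**Step 4**
Reactants: 4 8-bromo-3,5,7,4'-tetra-O-benzylafzelechin; 6 4,6-bis(benzyloxy)benzofuran-3(2H)-one
Product: 7 4,6-bis(benzyloxy)-2-(3,5,7,4'-tetra-O-benzylafzelechin-8-yl)benzofuran-3(2H)-one (C2 epimers)
Conditions: Pd(OAc)2 (5 mol %), 2-dicyclohexylphosphino-2',4',6'-triisopropylbiphenyl (10 mol %), NaOtBu, toluene, 90 °C, argon; AcOH quench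
Reagents that add atoms: none
Why: Palladium-catalysed ketone α-arylation (Buchwald–Hartwig type): oxidative addition into the C8–Br bond, exchange with the sodium enolate of 6 and C–C reductive elimination, with a bulky biaryl phosphine for the di-ortho-substituted bromide; the product is more acidic than 6 and rests as its enolate, so a second arylation is not expected, and the new enolisable C2 centre is left uncontrolled because step 5 planarises it again.

**Step 5**
Reactants: 7 4,6-bis(benzyloxy)-2-(3,5,7,4'-tetra-O-benzylafzelechin-8-yl)benzofuran-3(2H)-one; 8 4-(benzyloxy)benzyl bromide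
Product: 9 (2R)-4,6-bis(benzyloxy)-2-[4-(benzyloxy)benzyl]-2-(3,5,7,4'-tetra-O-benzylafzelechin-8-yl)benzofuran-3(2H)-one
Conditions: Cs2CO3, N-[4-(trifluoromethyl)benzyl]cinchoninium or -cinchonidinium bromide (10 mol %, pseudoenantiomer chosen for the configuration of 9), toluene, 0 °C→rt, argon; separation of the C2 epimers on silica
Reagents that add atoms: none
Why: Phase-transfer C-alkylation of an α-aryl ketone enolate with a benzylic bromide, in which the tight ion pair in toluene should favour attack through carbon over oxygen; the fully substituted centre is set under the influence of the chiral ammonium cation, since the flavan centres lie beyond ring A, and the (2R) epimer is separated from its diastereomer and its configuration secured by X-ray analysis or by correlation with 12.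

**Step 6**
Reactants: 9 (2R)-4,6-bis(benzyloxy)-2-[4-(benzyloxy)benzyl]-2-(3,5,7,4'-tetra-O-benzylafzelechin-8-yl)benzofuran-3(2H)-one
Product: 10 (2R)-2-(afzelechin-8-yl)-4,6-dihydroxy-2-(4-hydroxybenzyl)benzofuran-3(2H)-one
Conditions: H2 (1 atm), Pd(OH)2/C, THF/MeOH, rt; argon during isolation
Reagents that add atoms: none
Why: Catalytic hydrogenolysis of six aryl benzyl ethers and one alkyl benzyl ether; the flavan C2–O bond and the C2–O1 bond at the fully substituted carbon are hindered benzylic aryl ethers of the kind that survive debenzylation of flavan-3-ols, the ketone is deactivated as a vinylogous ester, and no stereocentre is touched.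

**Step 7**
Reactants: 10 (2R)-2-(afzelechin-8-yl)-4,6-dihydroxy-2-(4-hydroxybenzyl)benzofuran-3(2H)-one
Product: 12 target spiro biflavonoid (spiro carbon S; dihydrofuran CH S; flavan 2R 3S), via para-quinone methide 11 (not isolated)
Conditions: engineered eugenol oxidase variant (FAD-dependent, vanillyl-alcohol oxidase family), air (O2), catalase, KH2PO4/K2HPO4 buffer (50 mM, pH 7.5) with 10% v/v DMSO, 25 °C
Reagents that add atoms: none
Why: Proposed new method: the oxidase is expected to hold the 4-hydroxybenzyl phenol of 10 as its phenolate and to pass a hydride from the benzylic CH2 to N5 of the flavin, which gives the para-quinone methide 11, while O2 reoxidises the reduced flavin to H2O2, which catalase removes. The closest known reaction type is the oxidation of 4-alkylphenols and 4-(methoxymethyl)phenol to para-quinone methides by vanillyl-alcohol oxidase and eugenol oxidase with water as the nucleophile; new here are the size of the substrate and capture by an internal phenol. O7–H of ring A then adds to the exocyclic methide carbon in a 5-exo-trig closure that restores the aromatic ring and forms the dihydrofuran. The new CH centre is controlled by the adjacent fully substituted carbon: in the closure the aryl group should turn toward the ring oxygen O1 and away from the C3 carbonyl group, which is the (S) arrangement of 12, and because such para-hydroxybenzylic ethers can reopen to the quinone methide the centre can also settle under thermodynamic control. The step needs site selectivity among three benzylic positions para to a phenol (the benzyl CH2, flavan C2–H and flavan C4–H2); only the benzyl arm is an unhindered monohydric phenol on a flexible methylene, whereas flavan C2–H is tertiary and ring-bound and the ring A phenols carry two ortho substituents. Styrene formation, the usual fate of longer 4-alkylphenols with these enzymes, is excluded because the carbon next to the CH2 bears no hydrogen.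

## Compound list

1 | (+)-afzelechin, (2R,3S)-2-(4-hydroxyphenyl)chromane-3,5,7-triol | Oc1cc(O)c2c(c1)O[C@H](c1ccc(O)cc1)[C@@H](O)C2 | starting material
2 | 5,7,4'-tri-O-benzylafzelechin, (2R,3S)-5,7-bis(benzyloxy)-2-[4-(benzyloxy)phenyl]chroman-3-ol | c1ccccc1COc1cc(OCc3ccccc3)c2c(c1)O[C@H](c1ccc(OCc3ccccc3)cc1)[C@@H](O)C2 | intermediate (not isolated)
3 | 3,5,7,4'-tetra-O-benzylafzelechin, (2R,3S)-3,5,7-tris(benzyloxy)-2-[4-(benzyloxy)phenyl]chromane | c1ccccc1COc1cc(OCc3ccccc3)c2c(c1)O[C@H](c1ccc(OCc3ccccc3)cc1)[C@@H](OCc1ccccc1)C2 | intermediate
4 | 8-bromo-3,5,7,4'-tetra-O-benzylafzelechin | c1ccccc1COc1cc(OCc3ccccc3)c2c(c1Br)O[C@H](c1ccc(OCc3ccccc3)cc1)[C@@H](OCc1ccccc1)C2 | intermediate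
5 | 4,6-dihydroxybenzofuran-3(2H)-one | O=C1COc2cc(O)cc(O)c12 | starting material
6 | 4,6-bis(benzyloxy)benzofuran-3(2H)-one | O=C1COc2cc(OCc3ccccc3)cc(OCc3ccccc3)c12 | intermediate
7 | 4,6-bis(benzyloxy)-2-{(2R,3S)-3,5,7-tris(benzyloxy)-2-[4-(benzyloxy)phenyl]chroman-8-yl}benzofuran-3(2H)-one, benzofuranone C2 unassigned | O=C1c2c(OCc3ccccc3)cc(OCc3ccccc3)cc2OC1c1c(OCc2ccccc2)cc(OCc2ccccc2)c2c1O[C@H](c1ccc(OCc3ccccc3)cc1)[C@@H](OCc1ccccc1)C2 | intermediate
8 | 4-(benzyloxy)benzyl bromide, 1-(benzyloxy)-4-(bromomethyl)benzene | BrCc1ccc(OCc2ccccc2)cc1 | starting material
9 | (2R)-4,6-bis(benzyloxy)-2-[4-(benzyloxy)benzyl]-2-{(2R,3S)-3,5,7-tris(benzyloxy)-2-[4-(benzyloxy)phenyl]chroman-8-yl}benzofuran-3(2H)-one | O=C1c2c(OCc3ccccc3)cc(OCc3ccccc3)cc2O[C@]1(Cc1ccc(OCc2ccccc2)cc1)c1c(OCc2ccccc2)cc(OCc2ccccc2)c2c1O[C@H](c1ccc(OCc3ccccc3)cc1)[C@@H](OCc1ccccc1)C2 | intermediate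
10 | (2R)-4,6-dihydroxy-2-(4-hydroxybenzyl)-2-[(2R,3S)-3,5,7-trihydroxy-2-(4-hydroxyphenyl)chroman-8-yl]benzofuran-3(2H)-one | O=C1c2c(O)cc(O)cc2O[C@]1(Cc1ccc(O)cc1)c1c(O)cc(O)c3c1O[C@H](c1ccc(O)cc1)[C@@H](O)C3 | intermediate
11 | para-quinone methide, (2R)-4,6-dihydroxy-2-[(4-oxocyclohexa-2,5-dien-1-ylidene)methyl]-2-[(2R,3S)-3,5,7-trihydroxy-2-(4-hydroxyphenyl)chroman-8-yl]benzofuran-3(2H)-one | O=C1c2c(O)cc(O)cc2O[C@]1(C=C1C=CC(=O)C=C1)c1c(O)cc(O)c3c1O[C@H](c1ccc(O)cc1)[C@@H](O)C3 | intermediate (not isolated)
12 | spiro ketone in which C2 (S) of 4,6-dihydroxybenzofuran-3(2H)-one is C3 of a 2-(4-hydroxyphenyl)-2,3-dihydrofuran (C2 S, aryl cis to the benzofuranone ring oxygen) fused at O7/C8 to (2R,3S)-afzelechin; the (S) spiro descriptor is the same spatial arrangement as (2R) in 9–11 | O=C1c2c(O)cc(O)cc2O[C@]12c1c(cc(O)c3c1O[C@H](c1ccc(O)cc1)[C@@H](O)C3)O[C@H]2c1ccc(O)cc1 | target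

## Step count and least certain steps

Total: 7 steps. Longest linear sequence: 6 steps (1, 2, 4, 5, 6, 7 from afzelechin); step 3 is a one-step branch.

**Step 7 (key step).** The most likely failure is lack of turnover, because the benzyl arm ends in a fully substituted carbon with two aryl groups and may not reach the flavin. If turnover occurs, hydride abstraction at another benzylic C–H para to a phenol, capture of the quinone methide by water instead of O7, or poor facial selectivity in the closure may follow.

The fallback uses known chemistry, sets out from 7 and returns at 12; the benzylic carbon is brought in at the alcohol oxidation level and ionised rather than dehydrogenated. The lithium enolate of 7 (LiN(SiMe3)2, THF, −78 °C) is added to 4-(benzyloxy)benzaldehyde and quenched cold to give the aldol adduct 4,6-bis(benzyloxy)-2-{[4-(benzyloxy)phenyl](hydroxy)methyl}-2-(3,5,7,4'-tetra-O-benzylafzelechin-8-yl)benzofuran-3(2H)-one F1. Its epimer with the spatial arrangement of 9 is (2S) by the priority rules and is separated; the carbinol configuration is irrelevant. With BF3·OEt2 and pentamethylbenzene in CH2Cl2 at −40 °C the 4-benzyloxybenzylic carbinol ionises, the O7 benzyl ether oxygen closes the dihydrofuran 5-exo, and the oxonium ion gives up its benzyl group to the scavenger, as in pterocarpan closures of 2'-O-protected isoflavan-4-ols. This gives the hexa-O-benzyl ether of 12 F2. Hydrogenolysis (H2, Pd(OH)2/C, THF/MeOH) then gives 12.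

**Step 4.** Oxidative addition into the very electron-rich, di-ortho-substituted bromide 4 may be slow, so that base-induced self-condensation of 6 or reduction of 4 takes over.

The fallback sets out from 3 and 6 and returns at 7, replacing cross-coupling with electrophilic substitution. The potassium enolate of 6 (KN(SiMe3)2, THF, −78 °C) is hydroxylated with 2-(phenylsulfonyl)-3-phenyloxaziridine to 4,6-bis(benzyloxy)-2-hydroxybenzofuran-3(2H)-one F3, the ring-closed hemiacetal of an arylglyoxal. With BF3·OEt2 in CH2Cl2 its aldehyde form hydroxyalkylates 3 at C8 (Friedel–Crafts), and the doubly activated benzylic carbinol is displaced by the neighbouring phenol to close the benzofuranone and give 7.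

**Step 5.** Alkylation through the enolate oxygen may compete at this hindered carbon, and the facial bias from the catalyst may be low, which would waste material as the (2S) epimer.

The fallback sets out from 7 and returns at 9. The enolate is deliberately O-alkylated with 8 (Cs2CO3, DMF) to the enol ether 4,6-bis(benzyloxy)-3-{[4-(benzyloxy)benzyl]oxy}-2-(3,5,7,4'-tetra-O-benzylafzelechin-8-yl)benzofuran F4. Catalytic Sc(OTf)3 in CH2Cl2 then induces the 1,3-shift of the 4-benzyloxybenzyl group from oxygen to C2 through its ion pair, giving 9 as an epimer mixture that is separated as before.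

**Step 6.** Prolonged hydrogenation may reduce the aryl ketone or cleave the benzylic C2–O1 bond.

The fallback sets out from 9 and returns at 10, replacing reductive with Lewis-acid debenzylation: BCl3 with pentamethylbenzene as benzyl scavenger in CH2Cl2 at −78 °C. It makes no new compound (F0).

## Further compounds

F1 | step 7 | (2S)-4,6-bis(benzyloxy)-2-{[4-(benzyloxy)phenyl](hydroxy)methyl}-2-{(2R,3S)-3,5,7-tris(benzyloxy)-2-[4-(benzyloxy)phenyl]chroman-8-yl}benzofuran-3(2H)-one, carbinol centre unassigned | O=C1c2c(OCc3ccccc3)cc(OCc3ccccc3)cc2O[C@]1(C(O)c1ccc(OCc2ccccc2)cc1)c1c(OCc2ccccc2)cc(OCc2ccccc2)c2c1O[C@H](c1ccc(OCc3ccccc3)cc1)[C@@H](OCc1ccccc1)C2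
F2 | step 7 | hexa-O-benzyl ether of 12 (benzyl on the benzofuranone 4-O and 6-O, flavan 3-O, 5-O and 4'-O, and the dihydrofuran aryl 4-O) | O=C1c2c(OCc3ccccc3)cc(OCc3ccccc3)cc2O[C@]12c1c(cc(OCc3ccccc3)c3c1O[C@H](c1ccc(OCc4ccccc4)cc1)[C@@H](OCc1ccccc1)C3)O[C@H]2c1ccc(OCc2ccccc2)cc1
F3 | step 4 | 4,6-bis(benzyloxy)-2-hydroxybenzofuran-3(2H)-one | O=C1C(O)Oc2cc(OCc3ccccc3)cc(OCc3ccccc3)c12
F4 | step 5 | 4,6-bis(benzyloxy)-3-{[4-(benzyloxy)benzyl]oxy}-2-{(2R,3S)-3,5,7-tris(benzyloxy)-2-[4-(benzyloxy)phenyl]chroman-8-yl}benzofuran | C(Oc1c(-c2c(OCc3ccccc3)cc(OCc3ccccc3)c3c2O[C@H](c2ccc(OCc4ccccc4)cc2)[C@@H](OCc2ccccc2)C3)oc2cc(OCc3ccccc3)cc(OCc3ccccc3)c12)c1ccc(OCc2ccccc2)cc1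
F0 | step 6 | none | none
A1 | alternative 1 | (E)-2-(flavan-8-yl)-3-[4-(methoxymethoxy)phenyl]prop-2-en-1-ol, flavan = (2R,3S)-3,5,7-tris(methoxymethoxy)-2-[4-(methoxymethoxy)phenyl]chromane | OC/C(=C/c1ccc(OCOC)cc1)c1c(OCOC)cc(OCOC)c2c1O[C@H](c1ccc(OCOC)cc1)[C@@H](OCOC)C2
A2 | alternative 1 | cis-2,3-diaryl-2,3-epoxy alcohol from A1 | OC[C@]1(O[C@@H]1c1ccc(OCOC)cc1)c1c(OCOC)cc(OCOC)c3c1O[C@H](c1ccc(OCOC)cc1)[C@@H](OCOC)C3
A3 | alternative 2 | spiro ketone with free ring D phenol and (1S,2S)-1-aryl-1,2-dihydroxypropyl side chain, five methoxymethyl ethers | O=C1c2c(OCOC)cc(OCOC)cc2O[C@]12c1c(cc(OCOC)c(C[C@H](O)[C@@H](O)c3ccc(OCOC)cc3)c1O)O[C@H]2c1ccc(OCOC)cc1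
A4 | alternative 2 | target as its 3-O-formate carrying five methoxymethyl ethers | O=C1c2c(OCOC)cc(OCOC)cc2O[C@]12c1c(cc(OCOC)c3c1O[C@H](c1ccc(OCOC)cc1)[C@@H](OC=O)C3)O[C@H]2c1ccc(OCOC)cc1
A5 | alternative 3 | methyl 3-hydroxy-2-aryl-2,3-dihydrofuro-fused flavan-3-carboxylate (tertiary hydroxy ester; aryl = 4-(triisopropylsilyloxy)phenyl) | O[C@@]1(C(=O)OC)c2c(cc(OCOC)c3c2O[C@H](c2ccc(OCOC)cc2)[C@@H](OCOC)C3)O[C@@H]1c1ccc(O[Si](C(C)C)(C(C)C)C(C)C)cc1
A6 | alternative 3 | 3,5-bis(methoxymethoxy)-2-(trimethylsilyl)phenyl trifluoromethanesulfonate | COCOc1cc(OCOC)c([Si](C)(C)C)c(OS(=O)(=O)C(F)(F)F)c1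
A7 | alternative 3 | protected spiro ketone with the target spiro configuration, epimeric at the dihydrofuran CH | O=C1c2c(OCOC)cc(OCOC)cc2O[C@]12c1c(cc(OCOC)c3c1O[C@H](c1ccc(OCOC)cc1)[C@@H](OCOC)C3)O[C@@H]2c1ccc(O[Si](C(C)C)(C(C)C)C(C)C)cc1
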